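**Plan**
- Retrosynthetic cuts: (i) the lactone C3–CH2Ar bond (enolate alkylation) gives lactone 16 and benzylic bromide 22; (ii) the lactone C3–C4 bond (ring closure by Rh-carbenoid C–H insertion) gives diazoacetate 15; (iii) the furan O1–C2 bond and, in both C6C3 appendages, the ArCH(O)–CH(Ar') bond (aldol) lead back to one arylacetyl imide and O-benzylvanillin.
- Forward: one anti-aldol gives diol 11, which is used twice. Half A is silylated, hydroborated, diazoacetylated and closed to the lactone. Half B is cyclised by acid to the dihydrobenzofuran and its allyl group is cut down to CH2Br. Alkylation joins the halves; two deprotections follow.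
- Enabling feature: lactone C4 is a CH flanked only by CH2 groups (C3, C5, benzylic CH2). In the open ester O1–C5H2–C4H2–CH2Ar it is an unactivated prochiral methylene five atoms from a carbenoid placed on C3, so the five-membered lactone forms directly at the final oxidation level.
- Stereochemistry: both propane-1,3-diol centres and furan C3 come from the auxiliary-controlled anti-aldol; furan C2 is set trans to C3 on ring closure; lactone C4 is set by the chiral Rh(II) carboxamidate; lactone C3 is set trans to C4 by substrate control.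

Key step: step 9

Assumption: the Mg-catalysed aldol is taken to occur on the chelated (Z)-enolate face anti to the auxiliary's benzyl group, and Rh2(4S-MPPIM)4 is taken to give (S)-β-benzyl-γ-butyrolactones, hence the (S)-auxiliary and the 4S catalyst; if either sense is the reverse, the antipode is used.

Shorthand in names: PMB = 4-methoxybenzyl, Bn = benzyl, TBS = tert-butyldimethylsilyl, TIPS = triisopropylsilyl.

**Route**

Step 1
Reactants: 1 5-allyl-2-hydroxy-3-methoxybenzaldehyde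
Product: 2 5-allyl-3-methoxy-2-(PMB-oxy)benzaldehyde
Conditions: PMBCl, K2CO3, Bu4NI (cat.), DMF, 60 °C
Reagents that add atoms: 4-methoxybenzyl chloride, COc1ccc(CCl)cc1
Why: Williamson etherification of the only phenol; PMB is chosen because acid removes it in the B series (step 10) and hydrogenolysis removes it in the A series (step 17).

Step 2
Reactants: 2 5-allyl-3-methoxy-2-(PMB-oxy)benzaldehyde
Product: 4 [5-allyl-3-methoxy-2-(PMB-oxy)phenyl]acetic acid, via trichloromethyl carbinol 3 (not isolated)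
Conditions: CCl3CO2Na, CCl3CO2H, DMF, rt; then NaBH4, NaOH, t-BuOH–H2O, 55 °C; citric acid work-up
Reagents that add atoms: sodium trichloroacetate, [Na+].[O-]C(=O)C(Cl)(Cl)Cl; sodium hydroxide, [Na+].[OH-]
Why: Jocic-type reductive homologation, in which trichloromethide adds to the aldehyde, base closes the gem-dichloroepoxide, hydride opens it at the benzylic carbon and the resulting acyl chloride is hydrolysed to the one-carbon-longer arylacetic acid.

Step 3
Reactants: 4 [5-allyl-3-methoxy-2-(PMB-oxy)phenyl]acetic acid; 5 (S)-4-benzyloxazolidin-2-one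
Product: 7 (S)-3-{[5-allyl-3-methoxy-2-(PMB-oxy)phenyl]acetyl}-4-benzyloxazolidin-2-one, via mixed pivalic anhydride 6 (not isolated)
Conditions: PivCl, Et3N, THF, −20 °C; then 5, LiCl, rt
Reagents that add atoms: none
Why: N-acylation of the oxazolidinone by the mixed anhydride under LiCl/Et3N, which avoids strong base at the acidic arylacetyl CH2.

Step 4
Reactants: 7 (S)-3-{[5-allyl-3-methoxy-2-(PMB-oxy)phenyl]acetyl}-4-benzyloxazolidin-2-one; 8 4-benzyloxy-3-methoxybenzaldehyde
Product: 9 (S)-3-[(2R,3S)-2-[5-allyl-3-methoxy-2-(PMB-oxy)phenyl]-3-(4-benzyloxy-3-methoxyphenyl)-3-(trimethylsilyloxy)propanoyl]-4-benzyloxazolidin-2-one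
Conditions: MgCl2 (10 mol%), Et3N, TMSCl, EtOAc, rt
Reagents that add atoms: chlorotrimethylsilane, C[Si](C)(C)Cl
Why: Magnesium-halide-catalysed direct anti-aldol of an N-acyloxazolidinone with an aromatic aldehyde, in which the chelated (Z)-magnesium enolate should add through a boat transition state on the face away from the 4-benzyl group (C-2 R) with anti topicity (C-3 S), while O-silylation drives turnover and blocks retro-aldol.

Step 5
Reactants: 9 the anti-aldol TMS ether
Product: 11 (1S,2S)-2-[5-allyl-3-methoxy-2-(PMB-oxy)phenyl]-1-(4-benzyloxy-3-methoxyphenyl)propane-1,3-diol, via silyl ether alcohol 10 (not isolated)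
Conditions: LiBH4, MeOH (1 equiv), THF, 0 °C; then K2CO3, MeOH, rt
Reagents that add atoms: none
Why: Reductive cleavage of the N-acyloxazolidinone to the primary alcohol (auxiliary recovered) followed by methanolysis of the TMS ether; no stereocentre is touched once the carbonyl is gone.

Step 6
Reactants: 11 the anti-diol
Product: 12 the 1,3-bis-O-TBS ether of 11
Conditions: TBSOTf, 2,6-lutidine, CH2Cl2, −78 to 0 °C
Reagents that add atoms: tert-butyldimethylsilyl triflate, CC(C)(C)[Si](C)(C)OS(=O)(=O)C(F)(F)F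
Why: Silylation of both hydroxyl groups, the hindered benzylic one included, so that no O–H bond is present for the carbenoid and enolate steps and the final unmasking can be done with fluoride instead of acid.

Step 7
Reactants: 12 the bis-TBS ether
Product: 13 3-{3-[(1S,2S)-1-(4-benzyloxy-3-methoxyphenyl)-1,3-bis(TBS-oxy)propan-2-yl]-5-methoxy-4-(PMB-oxy)phenyl}propan-1-ol
Conditions: 9-BBN, THF, 0 °C to rt; then NaOH, H2O2, 0 °C
Reagents that add atoms: hydrogen peroxide, OO
Why: Anti-Markovnikov hydroboration–oxidation of the terminal allyl group, the only alkene present, gives the 3-arylpropanol.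

Step 8
Reactants: 13 the 3-arylpropanol
Product: 15 the diazoacetate of 13, via glyoxylate tosylhydrazone 14 (not isolated)
Conditions: TsNHN=CHCOCl, PhNMe2, CH2Cl2, 0 °C; then Et3N, 0 °C to rt
Reagents that add atoms: glyoxylic acid chloride p-toluenesulfonylhydrazone, Cc1ccc(cc1)S(=O)(=O)NN=CC(=O)Cl
Why: Acylation of the primary alcohol followed by base-induced loss of sulfinate from the tosylhydrazone (Bamford–Stevens-type diazo formation) gives the diazoacetate in one flask.

Step 9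
Reactants: 15 the 3-arylpropyl diazoacetate
Product: 16 (S)-4-{3-[(1S,2S)-1-(4-benzyloxy-3-methoxyphenyl)-1,3-bis(TBS-oxy)propan-2-yl]-5-methoxy-4-(PMB-oxy)benzyl}dihydrofuran-2(3H)-one
Conditions: Rh2(4S-MPPIM)4 (1 mol%), CH2Cl2, reflux, 15 added by syringe pump over 10 h
Reagents that add atoms: none
Why: The Rh(II) carboxamidate expels N2 from 15 to give an electrophilic carbenoid at the future C3, which inserts in a concerted, asynchronous three-centre transition state into one of the two diastereotopic C–H bonds of the CH2 β to the ester oxygen, forming the C3–C4 bond. The closest known reaction type is the chiral dirhodium(II) carboxamidate-catalysed C–H insertion of 3-arylpropyl diazoacetates to β-benzyl-γ-butyrolactones used for lignan lactones. The lactone closes in a 1,5-insertion mode through a five-membered transition state, the ester O–CH2 serving as the tether. The new stereocentre C4 (S) is set by the catalyst, whose chiral imidazolidinone ligands differentiate the two prochiral hydrogens; the side-chain stereocentres are too remote to interfere. The step needs regioselectivity for the γ-lactone over insertion at O–CH2 (β-lactone) or the benzylic CH2 (δ-lactone) and chemoselectivity over aromatic cycloaddition, ether-ylide formation and carbene dimerisation. The weakly electrophilic carboxamidate carbenoid, the preference for five-membered closure, slow addition and the absence of any O–H group should secure this.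

Step 10
Reactants: 11 the anti-diol
Product: 17 [(2R,3S)-5-allyl-2-(4-benzyloxy-3-methoxyphenyl)-7-methoxy-2,3-dihydrobenzofuran-3-yl]methanol
Conditions: TFA, anisole, CH2Cl2, 0 °C; then K2CO3, MeOH work-up
Reagents that add atoms: none
Why: TFA cleaves the PMB ether (cation trapped by anisole) and ionises the 4-benzyloxybenzylic alcohol, and the freed ortho-phenol captures the cation in a 5-exo cycloetherification that places the 2-aryl group trans to the C-3 hydroxymethyl group (C-3 unchanged, C-2 set R under control of C-3).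

Step 11
Reactants: 17 the dihydrobenzofuran alcohol
Product: 18 the O-TBS ether of 17
Conditions: TBSCl, imidazole, DMF, rt
Reagents that add atoms: tert-butyldimethylsilyl chloride, CC(C)(C)[Si](C)(C)Cl
Why: Standard silylation of the primary alcohol so that it survives bromination and the enolate alkylation.

Step 12
Reactants: 18 the 5-allyl dihydrobenzofuran
Product: 19 the (E)-5-(prop-1-enyl) isomer of 18
Conditions: RuHCl(CO)(PPh3)3 (2 mol%), toluene, 80 °C
Reagents that add atoms: none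
Why: Ruthenium-hydride-catalysed alkene isomerisation moves the double bond into conjugation with the arene, giving the thermodynamically preferred E-styrene.

Step 13
Reactants: 19 the propenyl arene
Product: 21 the 5-(hydroxymethyl) dihydrobenzofuran, via aldehyde 20 (not isolated)
Conditions: O3, CH2Cl2–MeOH, −78 °C (Sudan III end-point); then NaBH4, −78 to 0 °C
Reagents that add atoms: ozone, O=[O+][O-]
Why: Ozonolysis of the electron-rich styrenyl double bond, far more reactive than the arenes, followed by in-flask borohydride reduction gives the benzylic alcohol directly.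

Step 14
Reactants: 21 the benzylic alcohol
Product: 22 (2R,3S)-2-(4-benzyloxy-3-methoxyphenyl)-5-(bromomethyl)-3-(TBS-oxymethyl)-7-methoxy-2,3-dihydrobenzofuran
Conditions: CBr4, PPh3, 2,6-lutidine, CH2Cl2, 0 °C; used at once
Reagents that add atoms: carbon tetrabromide, BrC(Br)(Br)Br
Why: Appel bromination under neutral conditions converts the activated benzylic alcohol to the bromide without disturbing the silyl ether or the benzylic ether of the furan ring.

Step 15
Reactants: 16 the (S)-β-benzyl lactone; 22 the benzylic bromide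
Product: 23 the (3S,4S)-3,4-dibenzyl lactone carrying three TBS, two Bn and one PMB ether
Conditions: LiHMDS, THF, −78 °C; then 22, DMPU, −78 to −30 °C
Reagents that add atoms: none
Why: Alkylation of the lactone lithium enolate occurs anti to the C-4 benzyl substituent, giving the trans-3,4-disubstituted lactone (C-3 S) as in standard dibenzylbutyrolactone lignan synthesis; trans is also the thermodynamic isomer.

Step 16
Reactants: 23 the fully protected lactone
Product: 24 the triol with two Bn and one PMB ether remaining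
Conditions: TBAF, AcOH, THF, 0 °C to rt
Reagents that add atoms: none
Why: Buffered fluoride removes the three TBS ethers without acid, so the benzylic carbinol cannot ionise, and the trans lactone is stable to the mildly basic medium.

Step 17
Reactants: 24 the triol
Product: 25 CNP0199264.1
Conditions: H2 (1 atm), 10% Pd/C, EtOAc–EtOH, rt
Reagents that add atoms: none
Why: Neutral hydrogenolysis removes the two benzyl ethers and the PMB ether; acid is avoided because the freed 2-hydroxyaryl and 4-hydroxybenzylic alcohol pair would cyclise, and neutral Pd/C should leave the benzylic C–O bonds of the furan ring and the carbinol intact.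

**Compound list**

1 | 5-allyl-2-hydroxy-3-methoxybenzaldehyde | C=CCc1cc(C=O)c(O)c(OC)c1 | starting material
2 | 5-allyl-3-methoxy-2-(PMB-oxy)benzaldehyde | C=CCc1cc(C=O)c(OCc2ccc(OC)cc2)c(OC)c1 | intermediate
3 | 1-[5-allyl-3-methoxy-2-(PMB-oxy)phenyl]-2,2,2-trichloroethanol (racemic) | C=CCc1cc(C(O)C(Cl)(Cl)Cl)c(OCc2ccc(OC)cc2)c(OC)c1 | intermediate
4 | [5-allyl-3-methoxy-2-(PMB-oxy)phenyl]acetic acid | C=CCc1cc(CC(=O)O)c(OCc2ccc(OC)cc2)c(OC)c1 | intermediate
5 | (S)-4-benzyloxazolidin-2-one | O=C1N[C@@H](Cc2ccccc2)CO1 | starting material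
6 | mixed anhydride of 4 with pivalic acid | C=CCc1cc(CC(=O)OC(=O)C(C)(C)C)c(OCc2ccc(OC)cc2)c(OC)c1 | intermediate
7 | (S)-3-{[5-allyl-3-methoxy-2-(PMB-oxy)phenyl]acetyl}-4-benzyloxazolidin-2-one | C=CCc1cc(CC(=O)N2[C@@H](Cc3ccccc3)COC2=O)c(OCc2ccc(OC)cc2)c(OC)c1 | intermediate
8 | 4-benzyloxy-3-methoxybenzaldehyde | COc1cc(C=O)ccc1OCc1ccccc1 | starting material
9 | (S)-3-[(2R,3S)-2-[5-allyl-3-methoxy-2-(PMB-oxy)phenyl]-3-(4-benzyloxy-3-methoxyphenyl)-3-(trimethylsilyloxy)propanoyl]-4-benzyloxazolidin-2-one | COc1cc([C@@H](O[Si](C)(C)C)[C@H](C(=O)N2[C@@H](Cc3ccccc3)COC2=O)c2cc(CC=C)cc(OC)c2OCc2ccc(OC)cc2)ccc1OCc1ccccc1 | intermediate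
10 | (2S,3S)-2-[5-allyl-3-methoxy-2-(PMB-oxy)phenyl]-3-(4-benzyloxy-3-methoxyphenyl)-3-(trimethylsilyloxy)propan-1-ol | COc1cc([C@@H](O[Si](C)(C)C)[C@H](CO)c2cc(CC=C)cc(OC)c2OCc2ccc(OC)cc2)ccc1OCc1ccccc1 | intermediate
11 | (1S,2S)-2-[5-allyl-3-methoxy-2-(PMB-oxy)phenyl]-1-(4-benzyloxy-3-methoxyphenyl)propane-1,3-diol | COc1cc([C@@H](O)[C@H](CO)c2cc(CC=C)cc(OC)c2OCc2ccc(OC)cc2)ccc1OCc1ccccc1 | intermediate
12 | 1,3-bis-O-TBS ether of 11 | COc1cc([C@@H](O[Si](C)(C)C(C)(C)C)[C@H](CO[Si](C)(C)C(C)(C)C)c2cc(CC=C)cc(OC)c2OCc2ccc(OC)cc2)ccc1OCc1ccccc1 | intermediate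
13 | 3-{3-[(1S,2S)-1-(4-benzyloxy-3-methoxyphenyl)-1,3-bis(TBS-oxy)propan-2-yl]-5-methoxy-4-(PMB-oxy)phenyl}propan-1-ol | COc1cc([C@@H](O[Si](C)(C)C(C)(C)C)[C@H](CO[Si](C)(C)C(C)(C)C)c2cc(CCCO)cc(OC)c2OCc2ccc(OC)cc2)ccc1OCc1ccccc1 | intermediate
14 | glyoxylate p-toluenesulfonylhydrazone ester of 13 | COc1cc([C@@H](O[Si](C)(C)C(C)(C)C)[C@H](CO[Si](C)(C)C(C)(C)C)c2cc(CCCOC(=O)C=NNS(=O)(=O)c3ccc(C)cc3)cc(OC)c2OCc2ccc(OC)cc2)ccc1OCc1ccccc1 | intermediate
15 | diazoacetate of 13 | COc1cc([C@@H](O[Si](C)(C)C(C)(C)C)[C@H](CO[Si](C)(C)C(C)(C)C)c2cc(CCCOC(=O)C=[N+]=[N-])cc(OC)c2OCc2ccc(OC)cc2)ccc1OCc1ccccc1 | intermediate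
16 | (S)-4-{3-[(1S,2S)-1-(4-benzyloxy-3-methoxyphenyl)-1,3-bis(TBS-oxy)propan-2-yl]-5-methoxy-4-(PMB-oxy)benzyl}dihydrofuran-2(3H)-one | COc1cc([C@@H](O[Si](C)(C)C(C)(C)C)[C@H](CO[Si](C)(C)C(C)(C)C)c2cc(C[C@@H]3COC(=O)C3)cc(OC)c2OCc2ccc(OC)cc2)ccc1OCc1ccccc1 | intermediate
17 | [(2R,3S)-5-allyl-2-(4-benzyloxy-3-methoxyphenyl)-7-methoxy-2,3-dihydrobenzofuran-3-yl]methanol | C=CCc1cc(OC)c2c(c1)[C@@H](CO)[C@H](c1ccc(OCc3ccccc3)c(OC)c1)O2 | intermediate
18 | O-TBS ether of 17 | C=CCc1cc(OC)c2c(c1)[C@@H](CO[Si](C)(C)C(C)(C)C)[C@H](c1ccc(OCc3ccccc3)c(OC)c1)O2 | intermediate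
19 | (2R,3S)-2-(4-benzyloxy-3-methoxyphenyl)-3-(TBS-oxymethyl)-7-methoxy-5-[(E)-prop-1-enyl]-2,3-dihydrobenzofuran | C/C=C/c1cc(OC)c2c(c1)[C@@H](CO[Si](C)(C)C(C)(C)C)[C@H](c1ccc(OCc3ccccc3)c(OC)c1)O2 | intermediate
20 | (2R,3S)-2-(4-benzyloxy-3-methoxyphenyl)-3-(TBS-oxymethyl)-7-methoxy-2,3-dihydrobenzofuran-5-carbaldehyde | O=Cc1cc(OC)c2c(c1)[C@@H](CO[Si](C)(C)C(C)(C)C)[C@H](c1ccc(OCc3ccccc3)c(OC)c1)O2 | intermediate
21 | [(2R,3S)-2-(4-benzyloxy-3-methoxyphenyl)-3-(TBS-oxymethyl)-7-methoxy-2,3-dihydrobenzofuran-5-yl]methanol | OCc1cc(OC)c2c(c1)[C@@H](CO[Si](C)(C)C(C)(C)C)[C@H](c1ccc(OCc3ccccc3)c(OC)c1)O2 | intermediate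
22 | (2R,3S)-2-(4-benzyloxy-3-methoxyphenyl)-5-(bromomethyl)-3-(TBS-oxymethyl)-7-methoxy-2,3-dihydrobenzofuran | BrCc1cc(OC)c2c(c1)[C@@H](CO[Si](C)(C)C(C)(C)C)[C@H](c1ccc(OCc3ccccc3)c(OC)c1)O2 | intermediate
23 | (3S,4S)-3-{[(2R,3S)-2-(4-benzyloxy-3-methoxyphenyl)-3-(TBS-oxymethyl)-7-methoxy-2,3-dihydrobenzofuran-5-yl]methyl}-4-{3-[(1S,2S)-1-(4-benzyloxy-3-methoxyphenyl)-1,3-bis(TBS-oxy)propan-2-yl]-5-methoxy-4-(PMB-oxy)benzyl}dihydrofuran-2(3H)-one | COc1cc([C@@H](O[Si](C)(C)C(C)(C)C)[C@H](CO[Si](C)(C)C(C)(C)C)c2cc(C[C@@H]3COC(=O)[C@H]3Cc3cc(OC)c4c(c3)[C@@H](CO[Si](C)(C)C(C)(C)C)[C@H](c3ccc(OCc5ccccc5)c(OC)c3)O4)cc(OC)c2OCc2ccc(OC)cc2)ccc1OCc1ccccc1 | intermediate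
24 | tris-desilylated 23 (two Bn and one PMB ether remaining) | COc1cc([C@@H](O)[C@H](CO)c2cc(C[C@@H]3COC(=O)[C@H]3Cc3cc(OC)c4c(c3)[C@@H](CO)[C@H](c3ccc(OCc5ccccc5)c(OC)c3)O4)cc(OC)c2OCc2ccc(OC)cc2)ccc1OCc1ccccc1 | intermediate
25 | CNP0199264.1, (3S,4S)-4-{3-[(1S,2S)-1,3-dihydroxy-1-(4-hydroxy-3-methoxyphenyl)propan-2-yl]-4-hydroxy-5-methoxybenzyl}-3-{[(2R,3S)-2-(4-hydroxy-3-methoxyphenyl)-3-(hydroxymethyl)-7-methoxy-2,3-dihydrobenzofuran-5-yl]methyl}dihydrofuran-2(3H)-one | COc1cc([C@@H](O)[C@H](CO)c2cc(C[C@@H]3COC(=O)[C@H]3Cc3cc(OC)c4c(c3)[C@@H](CO)[C@H](c3ccc(O)c(OC)c3)O4)cc(OC)c2O)ccc1O | target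

**Step count**

Total steps: 17. Longest linear sequence: 13 steps (steps 1–5, 10–14, 15–17).

**Steps most likely to fail**

Step 9. The carbenoid may insert at the benzylic CH2 (δ-lactone), add to the electron-rich arene, dimerise at the concentration a large substrate requires, or discriminate the two prochiral hydrogens poorly. The fallback builds the same stereocentre by auxiliary-controlled enolate alkylation, setting out from 13 and returning at 16. Oxidation of 13 (TEMPO cat., PhI(OAc)2, MeCN–H2O) should give the 3-arylpropanoic acid F1. Acylation of (R)-4-benzyloxazolidin-2-one (PivCl, Et3N, LiCl, THF) should give the imide F2. Its sodium enolate (NaHMDS, THF, −78 °C) is alkylated with tert-butyl bromoacetate on the face away from the auxiliary's benzyl group to give the succinate-type imide F3. LiBH4–MeOH reduction of the imide carbonyl, with the tert-butyl ester left intact, should give the hydroxy ester F4. Alkoxide-mediated lactonisation (t-BuOK cat., THF, 0 °C) then closes 16.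

Step 4. The aldol may show poor facial or anti/syn selectivity, add slowly to the electron-rich aldehyde, or lose the α-aryl stereocentre by base-promoted epimerisation. The fallback forms the ArCH(OH)–CH bond by Felkin–Anh addition of an aryl Grignard reagent to a chiral α-aryl aldehyde, setting out from 4 and returning at 11. Acid 4 is coupled with (R)-4-benzyloxazolidin-2-one (PivCl, Et3N, LiCl) to give the antipodal-auxiliary imide F5. Titanium-enolate hydroxymethylation (TiCl4, i-Pr2NEt, s-trioxane, CH2Cl2, 0 °C) should give the (S)-2-aryl-3-hydroxypropanoyl imide F6. Silylation (TIPSOTf, 2,6-lutidine) gives the TIPS ether F7, and LiBH4 reduction gives the primary alcohol F8. Dess–Martin oxidation gives the α-aryl aldehyde F9, which is used at once. Addition of (4-benzyloxy-3-methoxyphenyl)magnesium bromide (THF, −78 °C) anti to the α-aryl group should give the anti mono-TIPS diol F10. TBAF then gives 11.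

Step 10. The 4-methoxybenzyl cation may C-alkylate the electron-rich rings, the benzylic cation may lose a proton to give a stilbene, or trans selectivity may be incomplete. The fallback separates unmasking from ring closure and closes the ring by SN2 displacement, setting out from 11 and returning at 18. Selective silylation of the primary hydroxyl (TBSCl, imidazole, CH2Cl2, 0 °C) should give the mono-TBS ether F11. PMB removal with a soft Lewis acid and nucleophile (MgBr2·OEt2, Me2S, CH2Cl2) should give the free phenol F12. Mitsunobu cycloetherification (PPh3, DIAD, THF, 0 °C) displaces the benzylic hydroxyl with inversion, which from the anti-diol gives the same trans ring, compound 18.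

**Further compounds**

F1 | step 9 | 3-{3-[(1S,2S)-1-(4-benzyloxy-3-methoxyphenyl)-1,3-bis(TBS-oxy)propan-2-yl]-5-methoxy-4-(PMB-oxy)phenyl}propanoic acid | COc1cc([C@@H](O[Si](C)(C)C(C)(C)C)[C@H](CO[Si](C)(C)C(C)(C)C)c2cc(CCC(=O)O)cc(OC)c2OCc2ccc(OC)cc2)ccc1OCc1ccccc1
F2 | step 9 | (R)-4-benzyl-3-(3-arylpropanoyl)oxazolidin-2-one derived from F1 | COc1cc([C@@H](O[Si](C)(C)C(C)(C)C)[C@H](CO[Si](C)(C)C(C)(C)C)c2cc(CCC(=O)N3[C@H](Cc4ccccc4)COC3=O)cc(OC)c2OCc2ccc(OC)cc2)ccc1OCc1ccccc1
F3 | step 9 | tert-butyl (3S)-3-[(R)-4-benzyl-2-oxooxazolidine-3-carbonyl]-4-arylbutanoate (aryl as in F1) | COc1cc([C@@H](O[Si](C)(C)C(C)(C)C)[C@H](CO[Si](C)(C)C(C)(C)C)c2cc(C[C@@H](CC(=O)OC(C)(C)C)C(=O)N3[C@H](Cc4ccccc4)COC3=O)cc(OC)c2OCc2ccc(OC)cc2)ccc1OCc1ccccc1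
F4 | step 9 | tert-butyl (3S)-4-aryl-3-(hydroxymethyl)butanoate (aryl as in F1) | COc1cc([C@@H](O[Si](C)(C)C(C)(C)C)[C@H](CO[Si](C)(C)C(C)(C)C)c2cc(C[C@@H](CC(=O)OC(C)(C)C)CO)cc(OC)c2OCc2ccc(OC)cc2)ccc1OCc1ccccc1
F5 | step 4 | (R)-3-{[5-allyl-3-methoxy-2-(PMB-oxy)phenyl]acetyl}-4-benzyloxazolidin-2-one | C=CCc1cc(CC(=O)N2[C@H](Cc3ccccc3)COC2=O)c(OCc2ccc(OC)cc2)c(OC)c1
F6 | step 4 | (R)-3-{(2S)-2-[5-allyl-3-methoxy-2-(PMB-oxy)phenyl]-3-hydroxypropanoyl}-4-benzyloxazolidin-2-one | C=CCc1cc([C@@H](CO)C(=O)N2[C@H](Cc3ccccc3)COC2=O)c(OCc2ccc(OC)cc2)c(OC)c1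
F7 | step 4 | O-TIPS ether of F6 | C=CCc1cc([C@@H](CO[Si](C(C)C)(C(C)C)C(C)C)C(=O)N2[C@H](Cc3ccccc3)COC2=O)c(OCc2ccc(OC)cc2)c(OC)c1
F8 | step 4 | (R)-2-[5-allyl-3-methoxy-2-(PMB-oxy)phenyl]-3-(TIPS-oxy)propan-1-ol | C=CCc1cc([C@@H](CO[Si](C(C)C)(C(C)C)C(C)C)CO)c(OCc2ccc(OC)cc2)c(OC)c1
F9 | step 4 | (S)-2-[5-allyl-3-methoxy-2-(PMB-oxy)phenyl]-3-(TIPS-oxy)propanal | C=CCc1cc([C@@H](CO[Si](C(C)C)(C(C)C)C(C)C)C=O)c(OCc2ccc(OC)cc2)c(OC)c1
F10 | step 4 | (1S,2S)-2-[5-allyl-3-methoxy-2-(PMB-oxy)phenyl]-1-(4-benzyloxy-3-methoxyphenyl)-3-(TIPS-oxy)propan-1-ol | COc1cc([C@@H](O)[C@H](CO[Si](C(C)C)(C(C)C)C(C)C)c2cc(CC=C)cc(OC)c2OCc2ccc(OC)cc2)ccc1OCc1ccccc1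
F11 | step 10 | (1S,2S)-2-[5-allyl-3-methoxy-2-(PMB-oxy)phenyl]-1-(4-benzyloxy-3-methoxyphenyl)-3-(TBS-oxy)propan-1-ol | COc1cc([C@@H](O)[C@H](CO[Si](C)(C)C(C)(C)C)c2cc(CC=C)cc(OC)c2OCc2ccc(OC)cc2)ccc1OCc1ccccc1
F12 | step 10 | 4-allyl-2-[(1S,2S)-1-(4-benzyloxy-3-methoxyphenyl)-1-hydroxy-3-(TBS-oxy)propan-2-yl]-6-methoxyphenol | COc1cc([C@@H](O)[C@H](CO[Si](C)(C)C(C)(C)C)c2cc(CC=C)cc(OC)c2O)ccc1OCc1ccccc1
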